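(Readings and results come from a simulation for an exercise, and the scatter is random.)

A catalyst that stayed whole is impossible in these runs, and one tally shows it. Target forms from substrate, coupling partner and catalyst, while catalyst slips reversibly into a dormant form, an off-cycle state.

all flasks: substrate 0.20 M; coupling partner 1.05 equiv
- Friday's: catalyst 5 mol%; the very flask that is asked about, followed so far
- Monday's: catalyst 2.5 mol%; run made earlier
- flask: catalyst 5 mol%

- Friday's (time / min: target / %): 4.00: 2.2; 10.0: 6.2; 20.0: 11.3; 30.0: 16.1; 40.0: 19.2; 50.0: 23.7; 60.0: 25.7
- Monday's (time / h: target / %): 0.667: 11.0; 1.33: 19.1; 2.00: 24.4; 2.50: 27.5; 3.00: 30.6; 4.00: 34.7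

(each reading ± 0.5 percentage points)

- apparent order in catalyst when 50% of the substrate are converted (percent change of the rate of making target for one percent more catalyst charged)

- reactions considered so far: substrate + coupling partner + catalyst -> catalyst + target; catalyst <-> dormant form

I divided the reagents' drain out of each reading. The tally is the integral, over conversion, of one over the product of the substrate and coupling partner left, so its speed follows the active catalyst. Friday's flask, scaled to Monday's loading, had a tally of 0.113 at 40.0 min, and Monday's flask had 0.117 at that moment, so I took the loss to follow the clock.

Friday's flask needs a tally of 0.930 at 50% conversion, which is 0.465 on Monday's scale. Monday's tally stood at 0.416 after 3.00 h and 0.500 after 4.00 h, so I estimated the arrival of Friday's flask near 3.58 h. Monday's speed from 2.50 h to 4.00 h, the readings around that time, was 0.0945 h⁻¹.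

Tally over speed gives the effective hours, 4.92 h. One percent more catalyst makes the tally run one percent faster, so Friday's flask arrives earlier by one percent of the effective hours and finds its catalyst fresher. With the loss following the clock, the order at fixed conversion is therefore one plus effective hours over the lifetime of the speed, which is the speed at arrival over its rate of fall.

Monday's two last one-hour speeds, 0.111 h⁻¹ and 0.0842 h⁻¹, give a lifetime of 3.68 h and an order of 2.34. That is the weak link, since neighbouring differences carry the scatter of 0.5 percentage points per reading. I reforged it over a longer span. Friday's first hour, scaled, ran at 0.163 h⁻¹, faster than Monday's last hour, which gives a lifetime of 4.53 h. I committed to an order of 2.09, as a high-side figure, since that lifetime reaches back to Friday's first hour, earlier than the arrival, and the return step should slow the fall.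

The forecast gave 1.3, within 1.08 to 1.75, on the ground that “More catalyst gets there sooner, with less deactivation”, and my figure stood above it.

Friday's flask gives 1.7, reaching 50% conversion at 3.50 h.

    substrate + coupling partner + catalyst → catalyst + target (k = 3.11 L² mol⁻² min⁻¹)
    catalyst ⇌ dormant form (K = 2.82, k = 0.00381 min⁻¹)

Its catalyst stood at 55.3% of the charge after 3.00 h and 37.7% after 6.00 h, a lifetime of 7.81 h across that stretch, longer than my reforged one. The effective hours, divided by the order's excess over one, put the lifetime at that conversion at 6.68 h.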